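**Plan** (target numbering: C1 = C=O, C2=C3 = ring alkene, C4 = CH2, C5 = C(OH)(C19H39), C6 = CH2)

1. Retrosynthesis: the C1 carbonyl is taken back to a silyl-protected allylic carbinol. The ring is then cut at C4–C5 and C2=C3 together, the reverse of a ring-closing allylboration of a C5 ketone by an allylboronate with boron on C2. That allylboronate comes from a 1,2-metallate shift of a vinyl group (C3, C4) from boron to C2. Last, the C19 chain is cut from C5 (Weinreb amide plus Grignard reagent).
2. Enabling feature: in the ring the tertiary carbinol C5 is homoallylic to C2=C3 (C5–C4–C3=C2), and C2 is tied back to C5 through C1 and C6. An allyl-metal with the metal on C2 and a ketone at C5 therefore close the six-membered ring with allylic transposition.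
3. Forward order: (R)-3-hydroxy-γ-butyrolactone supplies C5 (lactone carbonyl), C6, C1 (with its oxygen) and C2 (the OCH2 carbon). The chain is joined at C5, vinylboronic ester brings C3 and C4, and the ring closes in the key step. Desilylation and allylic oxidation finish.
4. Stereochemistry: C2 is set by (+)-sparteine-mediated lithiation, and C5 arises from C2 by chirality transfer through a boron-bridged transition state. The lactone centre (C1) is only a handle that turns any leak of selectivity into separable diastereomers; it is erased in the last step.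

Key step: step 6

Assumption: (+)-sparteine is taken to override the bias of the neighbouring silyloxy stereocentre in the deprotonation, and the ring closure is taken to run through the closed, boron-bridged transition state; if either sense is reversed, (−)-sparteine is used instead.

Step 1
Reactants: 1 (R)-3-hydroxy-γ-butyrolactone [(4R)-4-hydroxyoxolan-2-one]
Product: 2 (4R)-4-[(tert-butyldimethylsilyl)oxy]oxolan-2-one
Conditions: t-BuMe2SiCl, imidazole, DMF, rt
Reagents that add atoms: tert-butyldimethylsilyl chloride, CC(C)(C)[Si](C)(C)Cl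
Why: Imidazole-promoted silylation of the secondary alcohol (silyl ether formation) should proceed without touching the stereocentre.

Step 2
Reactants: 2 (4R)-4-[(tert-butyldimethylsilyl)oxy]oxolan-2-one
Product: 3 (3R)-3-[(tert-butyldimethylsilyl)oxy]-4-hydroxy-N-methoxy-N-methylbutanamide
Conditions: MeNH(OMe)·HCl, AlMe3, CH2Cl2, 0 °C → rt
Reagents that add atoms: N,O-dimethylhydroxylamine hydrochloride, CNOC.Cl
Why: Aminolysis of the lactone by the aluminium amide made from AlMe3 and the amine hydrochloride (Weinreb amide formation) should open the ring at the acyl carbon only and free the primary alcohol.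

Step 3
Reactants: 3 (3R)-3-[(tert-butyldimethylsilyl)oxy]-4-hydroxy-N-methoxy-N-methylbutanamide
Product: 4 (2R)-2-[(tert-butyldimethylsilyl)oxy]-4-[methoxy(methyl)amino]-4-oxobutyl 2,4,6-tri(propan-2-yl)benzoate
Conditions: 2,4,6-(i-Pr)3C6H2COCl, Et3N, DMAP (cat.), CH2Cl2, 40 °C
Reagents that add atoms: 2,4,6-tri(propan-2-yl)benzoyl chloride, CC(C)c1cc(C(C)C)c(C(=O)Cl)c(C(C)C)c1
Why: DMAP-catalysed acylation of the primary alcohol should install the hindered benzoate that later directs α-lithiation and acts as the leaving group in the 1,2-metallate shift.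

Step 4
Reactants: 4 (2R)-2-[(tert-butyldimethylsilyl)oxy]-4-[methoxy(methyl)amino]-4-oxobutyl 2,4,6-tri(propan-2-yl)benzoate; 5 1-bromononadecane
Product: 7 (2R)-2-[(tert-butyldimethylsilyl)oxy]-4-oxotricosyl 2,4,6-tri(propan-2-yl)benzoate, via nonadecylmagnesium bromide 6 (not isolated)
Conditions: 5, Mg, THF, 50 °C; then 4, THF, 0 °C; aq NH4Cl
Reagents that add atoms: none
Why: In the Weinreb ketone synthesis the chelated tetrahedral intermediate should stop the Grignard addition at the ketone, and the hindered benzoate should not be attacked.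

Step 5
Reactants: 7 (2R)-2-[(tert-butyldimethylsilyl)oxy]-4-oxotricosyl 2,4,6-tri(propan-2-yl)benzoate
Product: 8 (2R)-2-[(tert-butyldimethylsilyl)oxy]-4,4-dimethoxytricosyl 2,4,6-tri(propan-2-yl)benzoate
Conditions: MeOSiMe3, Me3SiOTf (cat.), CH2Cl2, −78 → −20 °C; pyridine
Reagents that add atoms: methoxytrimethylsilane, CO[Si](C)(C)C
Why: Aprotic acetalisation with an alkoxysilane and a silyl triflate catalyst at low temperature should mask the ketone as the acid-labile dimethyl ketal without β-elimination or loss of the silyl ether.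

Step 6
Reactants: 8 (2R)-2-[(tert-butyldimethylsilyl)oxy]-4,4-dimethoxytricosyl 2,4,6-tri(propan-2-yl)benzoate; 9 vinylboronic acid pinacol ester (2-ethenyl-4,4,5,5-tetramethyl-1,3,2-dioxaborolane)
Product: 15 (1S,5R)-5-[(tert-butyldimethylsilyl)oxy]-1-nonadecylcyclohex-3-en-1-ol, via lithiated benzoate 10 (not isolated), via boronate complex 11 (not isolated), via allylboronate 12 (not isolated), via keto allylboronate 13 (not isolated), via borate ester 14 (not isolated)
Conditions: s-BuLi, (+)-sparteine, Et2O, −78 °C; 9, −78 → 35 °C; then 1 M aq HCl, THF, rt → 40 °C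
Reagents that add atoms: water, O
Why: Proposed new method: (+)-sparteine-directed deprotonation removes the pro-R hydrogen next to the benzoate oxygen to give the configurationally stable organolithium 10, which adds to the boron of 9 with retention (11); the vinyl group then shifts from boron to carbon with inversion and loss of the benzoate (1,2-metallate rearrangement), which forms the C2–C3 bond and gives the (R)-allylboronate 12, and aqueous acid frees the C5 ketone (13), to which the allylboronate adds with allylic transposition (SE2′) so that the C4–C5 bond and the C2=C3 double bond arise together. The closest known reaction type is the one-pot lithiation–borylation of α-oxy organolithiums with vinylboron reagents followed by allylboration of an added aldehyde; new here are the tethered ketone as the electrophile and the tether on the boron-bearing carbon. The cyclohexene ring closes in a 6-exo-trig mode with respect to the C=O, with the allyl unit ending up inside the ring, through a boron-bridged boat transition state shaped like a bicyclo[2.2.2]octane (bridges C3–C4, B–O and C1–C6). The C5 stereocentre is controlled by the C2 stereocentre alone, because only one bridged arrangement exists for each configuration at C2: (R) at C2 gives (S) at C5, and C2 itself is controlled by the diamine. The step needs attack by the vinyl terminus without a prior 1,3-shift of boron and without β-elimination of the C1 silyloxy group; the pinacol ester should not undergo the 1,3-shift at these temperatures, attack through the boron-bearing carbon would give a four-membered ring, the silyl ether is a poor leaving group at −78 °C, and the (R) configuration at C1 keeps the silyloxy group on the side of the alkene bridge, away from the dioxaborolane.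

Step 7
Reactants: 15 (1S,5R)-5-[(tert-butyldimethylsilyl)oxy]-1-nonadecylcyclohex-3-en-1-ol
Product: 16 (1S,3R)-1-nonadecylcyclohex-4-ene-1,3-diol
Conditions: Bu4NF, THF, 0 °C → rt
Reagents that add atoms: none
Why: Fluoride-induced desilylation should free the secondary allylic alcohol while no carbonyl group is present that could suffer retro-aldol cleavage or dehydration.

Step 8
Reactants: 16 (1S,3R)-1-nonadecylcyclohex-4-ene-1,3-diol
Product: 17 (5S)-5-hydroxy-5-nonadecylcyclohex-2-en-1-one
Conditions: MnO2, CH2Cl2, rt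
Reagents that add atoms: none
Why: Allylic oxidation with MnO2 should convert only the secondary allylic alcohol into the enone under neutral conditions, which erases the temporary C1 stereocentre and spares the tertiary β-hydroxy ketone from dehydration to the phenol.

**Compound list**

1 | (R)-3-hydroxy-γ-butyrolactone, (4R)-4-hydroxyoxolan-2-one | O[C@H]1COC(=O)C1 | starting material
2 | (4R)-4-[(tert-butyldimethylsilyl)oxy]oxolan-2-one | CC(C)(C)[Si](C)(C)O[C@H]1COC(=O)C1 | intermediate
3 | (3R)-3-[(tert-butyldimethylsilyl)oxy]-4-hydroxy-N-methoxy-N-methylbutanamide | CON(C)C(=O)C[C@H](CO)O[Si](C)(C)C(C)(C)C | intermediate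
4 | (2R)-2-[(tert-butyldimethylsilyl)oxy]-4-[methoxy(methyl)amino]-4-oxobutyl 2,4,6-tri(propan-2-yl)benzoate | CON(C)C(=O)C[C@H](COC(=O)c1c(C(C)C)cc(C(C)C)cc1C(C)C)O[Si](C)(C)C(C)(C)C | intermediate
5 | 1-bromononadecane | CCCCCCCCCCCCCCCCCCCBr | starting material
6 | nonadecylmagnesium bromide | CCCCCCCCCCCCCCCCCCC[Mg]Br | intermediate
7 | (2R)-2-[(tert-butyldimethylsilyl)oxy]-4-oxotricosyl 2,4,6-tri(propan-2-yl)benzoate | CCCCCCCCCCCCCCCCCCCC(=O)C[C@H](COC(=O)c1c(C(C)C)cc(C(C)C)cc1C(C)C)O[Si](C)(C)C(C)(C)C | intermediate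
8 | (2R)-2-[(tert-butyldimethylsilyl)oxy]-4,4-dimethoxytricosyl 2,4,6-tri(propan-2-yl)benzoate | CCCCCCCCCCCCCCCCCCCC(OC)(OC)C[C@H](COC(=O)c1c(C(C)C)cc(C(C)C)cc1C(C)C)O[Si](C)(C)C(C)(C)C | intermediate
9 | vinylboronic acid pinacol ester, 2-ethenyl-4,4,5,5-tetramethyl-1,3,2-dioxaborolane | C=CB1OC(C)(C)C(C)(C)O1 | starting material
10 | (1R,2R)-2-[(tert-butyldimethylsilyl)oxy]-4,4-dimethoxy-1-lithiotricosyl 2,4,6-tri(propan-2-yl)benzoate | [Li][C@@H](OC(=O)c1c(C(C)C)cc(C(C)C)cc1C(C)C)[C@H](O[Si](C)(C)C(C)(C)C)CC(OC)(OC)CCCCCCCCCCCCCCCCCCC | intermediate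
11 | lithium ethenyl(pinacolato)borate complex carrying the (1R,2R)-1-benzoyloxy-2-silyloxy-4,4-dimethoxytricosyl group on boron | [Li+].C=C[B-]1(OC(C)(C)C(C)(C)O1)[C@@H](OC(=O)c2c(C(C)C)cc(C(C)C)cc2C(C)C)[C@H](O[Si](C)(C)C(C)(C)C)CC(OC)(OC)CCCCCCCCCCCCCCCCCCC | intermediate
12 | tert-butyl{[(3R,4R)-6,6-dimethoxy-3-(4,4,5,5-tetramethyl-1,3,2-dioxaborolan-2-yl)pentacos-1-en-4-yl]oxy}dimethylsilane | C=C[C@@H](B1OC(C)(C)C(C)(C)O1)[C@H](O[Si](C)(C)C(C)(C)C)CC(OC)(OC)CCCCCCCCCCCCCCCCCCC | intermediate
13 | (3R,4R)-4-[(tert-butyldimethylsilyl)oxy]-3-(4,4,5,5-tetramethyl-1,3,2-dioxaborolan-2-yl)pentacos-1-en-6-one | C=C[C@@H](B1OC(C)(C)C(C)(C)O1)[C@H](O[Si](C)(C)C(C)(C)C)CC(=O)CCCCCCCCCCCCCCCCCCC | intermediate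
14 | 2-{[(1S,5R)-5-[(tert-butyldimethylsilyl)oxy]-1-nonadecylcyclohex-3-en-1-yl]oxy}-4,4,5,5-tetramethyl-1,3,2-dioxaborolane | CCCCCCCCCCCCCCCCCCC[C@]1(OB2OC(C)(C)C(C)(C)O2)CC=C[C@H](O[Si](C)(C)C(C)(C)C)C1 | intermediate
15 | (1S,5R)-5-[(tert-butyldimethylsilyl)oxy]-1-nonadecylcyclohex-3-en-1-ol (hydroxyl and silyloxy trans) | CCCCCCCCCCCCCCCCCCC[C@]1(O)CC=C[C@H](O[Si](C)(C)C(C)(C)C)C1 | intermediate
16 | (1S,3R)-1-nonadecylcyclohex-4-ene-1,3-diol | CCCCCCCCCCCCCCCCCCC[C@]1(O)CC=C[C@H](O)C1 | intermediate
17 | (5S)-5-hydroxy-5-nonadecylcyclohex-2-en-1-one | CCCCCCCCCCCCCCCCCCC[C@]1(O)CC=CC(=O)C1 | target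

**Totals and risks**

Total step count: 8. Longest linear sequence: 8 steps (from 1).

Steps most likely to fail:

Step 6 (proposed new method). What may go wrong:
- β-elimination of the silyloxy group from the lithiated benzoate;
- protodeboronation of the allylboronate, or its attack on the oxocarbenium ion, during the acidic unmasking;
- a slow bridged ring closure, or an open transition state that would reverse the sense of chirality transfer.

Fallback with known chemistry only; it sets out from 3 and comes back at 15. Parikh–Doering oxidation of 3 (SO3·pyridine, DMSO, i-Pr2NEt) should give (3R)-3-[(tert-butyldimethylsilyl)oxy]-N-methoxy-N-methyl-4-oxobutanamide F1. Wittig methylenation (Ph3P=CH2, THF, −78 °C) should give (3R)-3-[(tert-butyldimethylsilyl)oxy]-N-methoxy-N-methylpent-4-enamide F2. Addition of the Grignard reagent 6 should give (3R)-3-[(tert-butyldimethylsilyl)oxy]tetracos-1-en-5-one F3. Addition of allylmagnesium bromide should give the tertiary alcohol as two C5 epimers, which are diastereomers because of the fixed silyloxy centre; chromatography should deliver (3R,5S)-3-[(tert-butyldimethylsilyl)oxy]-5-(prop-2-en-1-yl)tetracos-1-en-5-ol F4. Ring-closing metathesis of F4 with the second-generation Grubbs catalyst (CH2Cl2, 40 °C) should close the C2=C3 bond with loss of ethene and give 15.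

Step 5. What may go wrong: β-elimination of silanol from the β-silyloxy ketone, loss of the silyl ether, or loss of the labile ketal on purification.

Fallback: the ketone is masked by its oxidation level instead of as a ketal; it sets out from 7 and comes back at 15. Reduction with NaBH4 should give (2R)-2-[(tert-butyldimethylsilyl)oxy]-4-hydroxytricosyl 2,4,6-tri(propan-2-yl)benzoate F5 (both C4 epimers). Silylation with Et3SiCl and imidazole should give (2R)-2-[(tert-butyldimethylsilyl)oxy]-4-[(triethylsilyl)oxy]tricosyl 2,4,6-tri(propan-2-yl)benzoate F6. Lithiation–borylation with s-BuLi, (+)-sparteine and 9 should give the isolable tert-butyl{[(3R,4R)-3-(4,4,5,5-tetramethyl-1,3,2-dioxaborolan-2-yl)-6-[(triethylsilyl)oxy]pentacos-1-en-4-yl]oxy}dimethylsilane F7. Selective removal of the triethylsilyl group (HF·pyridine, pyridine, THF) should give (3R,4R)-4-[(tert-butyldimethylsilyl)oxy]-3-(4,4,5,5-tetramethyl-1,3,2-dioxaborolan-2-yl)pentacos-1-en-6-ol F8. Dess–Martin oxidation should give the keto allylboronate 13, which should cyclise to 15 as in step 6.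

Step 2. What may go wrong: migration of the silyl group to the primary oxygen, or relactonisation of the hydroxy amide.

Fallback: the order of events is changed; it sets out from 1 and comes back at 4. Aminolysis of the unprotected lactone with the same aluminium amide should give (3R)-3,4-dihydroxy-N-methoxy-N-methylbutanamide F9. The hindered acid chloride (Et3N, DMAP) should acylate only the primary hydroxyl to give (2R)-2-hydroxy-4-[methoxy(methyl)amino]-4-oxobutyl 2,4,6-tri(propan-2-yl)benzoate F10. Silylation of the remaining secondary alcohol (t-BuMe2SiOTf, 2,6-lutidine) should give 4.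

Further compounds

F1 | step 6 | (3R)-3-[(tert-butyldimethylsilyl)oxy]-N-methoxy-N-methyl-4-oxobutanamide | CON(C)C(=O)C[C@H](C=O)O[Si](C)(C)C(C)(C)C
F2 | step 6 | (3R)-3-[(tert-butyldimethylsilyl)oxy]-N-methoxy-N-methylpent-4-enamide | CON(C)C(=O)C[C@H](C=C)O[Si](C)(C)C(C)(C)C
F3 | step 6 | (3R)-3-[(tert-butyldimethylsilyl)oxy]tetracos-1-en-5-one | C=C[C@H](O[Si](C)(C)C(C)(C)C)CC(=O)CCCCCCCCCCCCCCCCCCC
F4 | step 6 | (3R,5S)-3-[(tert-butyldimethylsilyl)oxy]-5-(prop-2-en-1-yl)tetracos-1-en-5-ol | CCCCCCCCCCCCCCCCCCC[C@](O)(CC=C)C[C@@H](O[Si](C)(C)C(C)(C)C)C=C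
F5 | step 5 | (2R)-2-[(tert-butyldimethylsilyl)oxy]-4-hydroxytricosyl 2,4,6-tri(propan-2-yl)benzoate (both C4 epimers) | CCCCCCCCCCCCCCCCCCCC(O)C[C@H](COC(=O)c1c(C(C)C)cc(C(C)C)cc1C(C)C)O[Si](C)(C)C(C)(C)C
F6 | step 5 | (2R)-2-[(tert-butyldimethylsilyl)oxy]-4-[(triethylsilyl)oxy]tricosyl 2,4,6-tri(propan-2-yl)benzoate (both C4 epimers) | CCCCCCCCCCCCCCCCCCCC(O[Si](CC)(CC)CC)C[C@H](COC(=O)c1c(C(C)C)cc(C(C)C)cc1C(C)C)O[Si](C)(C)C(C)(C)C
F7 | step 5 | tert-butyl{[(3R,4R)-3-(4,4,5,5-tetramethyl-1,3,2-dioxaborolan-2-yl)-6-[(triethylsilyl)oxy]pentacos-1-en-4-yl]oxy}dimethylsilane (both C6 epimers) | C=C[C@@H](B1OC(C)(C)C(C)(C)O1)[C@H](O[Si](C)(C)C(C)(C)C)CC(O[Si](CC)(CC)CC)CCCCCCCCCCCCCCCCCCC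
F8 | step 5 | (3R,4R)-4-[(tert-butyldimethylsilyl)oxy]-3-(4,4,5,5-tetramethyl-1,3,2-dioxaborolan-2-yl)pentacos-1-en-6-ol (both C6 epimers) | C=C[C@@H](B1OC(C)(C)C(C)(C)O1)[C@H](O[Si](C)(C)C(C)(C)C)CC(O)CCCCCCCCCCCCCCCCCCC
F9 | step 2 | (3R)-3,4-dihydroxy-N-methoxy-N-methylbutanamide | CON(C)C(=O)C[C@H](CO)O
F10 | step 2 | (2R)-2-hydroxy-4-[methoxy(methyl)amino]-4-oxobutyl 2,4,6-tri(propan-2-yl)benzoate | CON(C)C(=O)C[C@H](COC(=O)c1c(C(C)C)cc(C(C)C)cc1C(C)C)O
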